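Take as the unit of time the meeting time: for electrophile and nucleophile charged about one to one, the fraction of electrophile left after any number of these units is one over one plus that number, a second-order hyperbola rather than an exponential. The charge here is 1.05 nucleophile per electrophile.

in all of them: electrophile 0.40 M
- Sunday's: nucleophile 0.42 M; free base 1.1 M; run made earlier
- Saturday's: nucleophile 0.42 M; free base 1.8 M; run made earlier
- flask: nucleophile 0.420 M; free base 0.800 M; time 10 min

- Sunday's (time / min: electrophile / %, product / %): 1.50: 23.2, 75.8; 4.00: 9.8, 88.5; 8.00: 4.5, 97.4; 12.0: 4.1, 97.6
- Saturday's (time / min: electrophile / %, product / %): 3.00: 12.6, 87.6; 6.00: 6.1, 91.6; 10.0: 2.5, 95.7; 12.0: 1.4, 96.9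

(scatter of a reading: 1 percentage point)

- part of the electrophile that has reacted at 10 min
- share of free nucleophile in free nucleophile and protonated nucleophile together, at 10 min

I read the unit from Sunday's first reading, 23.2% left at 1.50 min: 0.453 min, the meeting time. On Saturday's richer base it gives 13.1% left at 3.00 min, and 12.6% was read. So I hold that the amount of base, at these two charges, hardly moves the clock. The asked 10 min is 22.1 units, which leaves 4.33% and gives 95.7% reacted. The readings give me no free share, but the base charged is twice the electrophile, so I guess it stands above the forecast's.

The forecast takes the other view: “the acid released partly ties up nucleophile”. It points to a late sag on Sunday, but my clock gives 3.64% at 12.0 min, against 4.1% read, with a scatter of 1 percentage point. It says 96% reacted and a free share of 75%. We agree on the first number from opposite grounds and part on the second.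

The flask gives 96.0% and 85.5%.

    nucleophile + acid set free ⇌ protonated nucleophile, settled at all times (K = 70.0 M⁻¹)
    electrophile + nucleophile → acid set free + product (k = 0.140 M⁻¹ s⁻¹)
    acid set free + free base ⇌ salt of the base (K = 390 M⁻¹, k = 0.850 M⁻¹ s⁻¹)
    nucleophile ⇌ dormant form (K = 0.850, k = 0.00630 s⁻¹)

The forecast's share lies near what this flask holds early: at 1.00 min, free nucleophile is 18.4% of its charge and protonated nucleophile 7.40%, a free share of 71.3%. At that moment the meeting time leaves 31.2% of the electrophile, and the flask holds 31.9%.

In the neighbour flask with 0.10 M of nucleophile, that is the limiting reagent, so the ceiling is 25.0% reacted. The meeting time, stretched by the charge over the gap between charges, becomes 0.604 min, far shorter than 10 min, so that flask should reach its ceiling. It gives 24.9% reacted, with 75.1% of the electrophile left.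

The data are simulated with constants of no real substance.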